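A selectivity factor of 5.4 opened my ledger: substrate, the limiting reagent, leaves by two routes, and 84.3 % of what it loses enters as first product, the rest as other mono adduct.

substrate 0.80 M; partner 2.00 equiv; time 1.0 min

    substrate + partner → other mono adduct (k1 = 0.0041 M⁻¹ s⁻¹)
    partner + first product → bis adduct (k2 = 0.013 M⁻¹ s⁻¹)
    partner + other mono adduct → bis adduct (k3 = 0.068 M⁻¹ s⁻¹)
    substrate + partner → first product (k4 = 0.022 M⁻¹ s⁻¹)

- conversion of substrate at 1.0 min
- amount of first product at 1.0 min, in percent of the substrate charged

The steps consuming substrate and first product each carry one factor [partner], so dividing their rates removes it. What remains is κ = 0.498, the constant consuming first product over the total constant consuming substrate. With x the fraction of substrate left, first product as a fraction of the charge is 1.68·(x^κ − x), which peaks at 42.2 % with 24.9 % of the substrate left.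

The curve holds no time; to place x at the asked time I needed [partner], and each substrate lost costs between one and two partners. Integrating the second-order loss at cost one left 16.7 % and at cost two 28.5 %. I committed to the middle, 22.6 % left, a conversion of 77.4 %. The entries then read: first product 42.1 %, and the remaining 35.3 % as bis adduct plus whatever other mono adduct still stood.

The forecast gave 79.5 % and 41.9 %, with first product said to sit “near its broad maximum”. The simulation gave a conversion of 79.5 % and first product of 41.8 %.

Fed the simulated 20 % of substrate, the curve returned 41.8 %. For the neighbour flask with 1.20 equiv of partner and 40.4 % of substrate left, it returned 39.1 % against a simulated 39.1 %. This flask had not come to rest at 1.00 min: first product was being made at 0.829 of the rate it was used up, and 42 % of the partner remained. At 10.0 min, conversion stood at 99.3 % and bis adduct at 86.4 %; the curve, fed 0.678 % of substrate, gave 12.8 %, and first product read 12.8 %.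

(The rate constants come from no measurement.)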